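**Strategy.** Ring C of this (2S)-flavanone is cut into an O1–C2–C3 dinucleophile and a C4–C4a–C8a dielectrophile. The key step joins them in one flask. The C,O-dilithio species made from an (R)-chlorohydrin of ring B is C-acylated by a ring-A N-acylimidazole (C3–C4). The aryl ketone so formed activates its ortho C8a–F bond for SNAr by the C2 alkoxide (O1–C8a). The step exploits the ortho relation of C4 and C8a on ring A and the 1,3-relation of O1 and C3 across the preset stereocentre C2. The precursors are a chloro alcohol and a fluorobenzoic acid; prenyl sits para to fluorine, so it can only end at C6.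

Key step: step 8

Assumption: the SMILES corresponds to the 2S configuration; flavanone numbering is used (O1, C2, C3, C4, C4a, C5 to C8, C8a, primed locants for ring B); diols 1 and 8 are taken as purchasable.

**Step 1**
Reactants: 1 5-fluorobenzene-1,3-diol
Product: 2 1-fluoro-3,5-bis(methoxymethoxy)benzene
Conditions: NaH, MOMCl, DMF, 0 °C to rt
Reagents that add atoms: chloromethyl methyl ether (MOMCl), COCCl
Why: Williamson-type O-alkylation of both phenoxides gives the bis-acetal, which later directs the metalations.

**Step 2**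
Reactants: 2 1-fluoro-3,5-bis(methoxymethoxy)benzene; 3 1-bromo-3-methylbut-2-ene (prenyl bromide)
Product: 5 5-fluoro-1,3-bis(methoxymethoxy)-2-(3-methylbut-2-en-1-yl)benzene, via aryllithium 4 (not isolated)
Conditions: n-BuLi, Et2O, 0 °C to rt; then CuI (10 mol %), 3, −20 °C to rt
Reagents that add atoms: none
Why: Directed ortho-metalation: in ether both OMOM groups chelate n-BuLi and direct lithiation to the carbon between them, and Cu-catalysed SN2 allylation of aryllithium 4 should give the linear prenyl arene.

**Step 3**
Reactants: 5 5-fluoro-1,3-bis(methoxymethoxy)-2-(3-methylbut-2-en-1-yl)benzene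
Product: 7 6-fluoro-2,4-bis(methoxymethoxy)-3-(3-methylbut-2-en-1-yl)benzoic acid, via aryllithium 6 (not isolated)
Conditions: s-BuLi, TMEDA, THF, −78 °C; CO2; then 1 M HCl to pH 3, 0 °C
Reagents that add atoms: carbon dioxide, O=C=O
Why: Directed ortho-metalation at the only kind of ring C–H left, flanked by F and OMOM and kinetically the most acidic site at −78 °C (where the ortho-fluoroaryllithium keeps its LiF), followed by carboxylation.

**Step 4**
Reactants: 8 4-methoxybenzene-1,3-diol
Product: 9 1-methoxy-2,4-bis(methoxymethoxy)benzene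
Conditions: NaH, MOMCl, DMF, 0 °C to rt
Reagents that add atoms: chloromethyl methyl ether (MOMCl), COCCl
Why: Williamson-type O-alkylation protects both phenols of ring B as acetals that tolerate organolithium reagents.

**Step 5**
Reactants: 9 1-methoxy-2,4-bis(methoxymethoxy)benzene
Product: 10 1-bromo-5-methoxy-2,4-bis(methoxymethoxy)benzene
Conditions: NBS, MeCN, 0 °C
Reagents that add atoms: N-bromosuccinimide (NBS), O=C1CCC(=O)N1Br
Why: Electrophilic aromatic bromination should go to the carbon para to one OMOM group and ortho to the other, the most activated and least hindered position.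

**Step 6**
Reactants: 10 1-bromo-5-methoxy-2,4-bis(methoxymethoxy)benzene; 11 2-chloro-N-methoxy-N-methylacetamide
Product: 13 2-chloro-1-[5-methoxy-2,4-bis(methoxymethoxy)phenyl]ethan-1-one, via aryllithium 12 (not isolated)
Conditions: n-BuLi, THF, −78 °C; then 11, −78 to −40 °C; cold 1 M HCl work-up
Reagents that add atoms: none
Why: Bromine–lithium exchange followed by Weinreb ketone synthesis: the chelated tetrahedral adduct lets aryllithium 12 add only once, and the α-chloro ketone appears only on work-up.

**Step 7**
Reactants: 13 2-chloro-1-[5-methoxy-2,4-bis(methoxymethoxy)phenyl]ethan-1-one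
Product: 14 (1R)-2-chloro-1-[5-methoxy-2,4-bis(methoxymethoxy)phenyl]ethan-1-ol
Conditions: RuCl[(S,S)-TsDPEN](p-cymene) (1 mol %), HCO2H/Et3N 5:2, DMF, 25 °C
Reagents that add atoms: none
Why: Asymmetric transfer hydrogenation (Noyori type): the (S,S)-ligand complex delivers hydride to the carbonyl face fixed by the CH/π contact between its η6-arene and the aryl ketone, which should give the alcohol spatially analogous to (S)-1-arylethanols, named R here because CH2Cl outranks aryl; this sets the future C2.

**Step 8**
Reactants: 7 6-fluoro-2,4-bis(methoxymethoxy)-3-(3-methylbut-2-en-1-yl)benzoic acid; 14 (1R)-2-chloro-1-[5-methoxy-2,4-bis(methoxymethoxy)phenyl]ethan-1-ol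
Product: 18 (2S)-2-[5-methoxy-2,4-bis(methoxymethoxy)phenyl]-5,7-bis(methoxymethoxy)-6-(3-methylbut-2-en-1-yl)-2,3-dihydro-4H-chromen-4-one, via N-acylimidazole 15 (not isolated), via dilithio alkoxide 16 (not isolated), via lithium aldolate 17 (not isolated)
Conditions: (a) 7, CDI, THF, rt, argon purge, then NaH (1 equiv); (b) 14, n-BuLi (1 equiv), THF, −78 °C, then LiC10H8 (2 equiv), −78 °C; (c) solution b into a at −78 °C, then DMPU, −78 to 0 °C; AcOH, −20 °C
Reagents that add atoms: none
Why: Deprotonation and reductive lithiation of 14 at −78 °C give the β-oxido alkyllithium 16, whose C3 carbanion adds to N-acylimidazole 15 and expels imidazolide, so the C3–C4 bond forms and aryl ketone 17 is released in the flask (nucleophilic acyl substitution of an acylimidazole by an organolithium; the sequence is the alkyllithium counterpart of the known enolate C-acylation/SNAr annulation to chromones). The new C4 carbonyl is ortho to C8a–F, so on warming the C2 alkoxide adds to C8a and fluoride leaves from the Meisenheimer adduct (SNAr), which forms O1–C8a. Ring C closes by 6-exo-trig attack on C8a, the only carbon of ring A that bears a leaving group, and this fixes prenyl at C6 and not at C8. No stereocentre is made: C2 comes from 14 with its four bonds untouched, and the descriptor changes from R to S only because the CH2 group no longer carries chlorine. The step needs C-acylation before any O-acylation and no second addition to the ketone, which the far higher reactivity of C–Li at −78 °C, the inverse addition and the two ortho substituents of the ketone should secure. It also needs ring closure to outrun retro-aldol cleavage of 17 and enolisation of 18, for which the weakly basic imidazolide leaving group, the DMPU-activated alkoxide and the cold acetic acid quench are chosen.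

**Step 9**
Reactants: 18 (2S)-2-[5-methoxy-2,4-bis(methoxymethoxy)phenyl]-5,7-bis(methoxymethoxy)-6-(3-methylbut-2-en-1-yl)-2,3-dihydro-4H-chromen-4-one
Product: 19 Kushenol V, (2S)-2-(2,4-dihydroxy-5-methoxyphenyl)-5,7-dihydroxy-6-(3-methylbut-2-en-1-yl)-2,3-dihydro-4H-chromen-4-one
Conditions: 3 M aq HCl, MeOH, 45 °C
Reagents that add atoms: none
Why: Acid-catalysed acetal exchange with methanol removes the four MOM groups as dimethoxymethane under conditions mild enough that the prenyl alkene and the C2–O1 bond should stay intact, so the 2S configuration is carried through.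

**Compound list**
1 | 5-fluorobenzene-1,3-diol | Oc1cc(O)cc(F)c1 | starting material
2 | 1-fluoro-3,5-bis(methoxymethoxy)benzene | COCOc1cc(F)cc(OCOC)c1 | intermediate
3 | 1-bromo-3-methylbut-2-ene (prenyl bromide) | CC(C)=CCBr | starting material
4 | [4-fluoro-2,6-bis(methoxymethoxy)phenyl]lithium | [Li]c1c(OCOC)cc(F)cc1OCOC | intermediate
5 | 5-fluoro-1,3-bis(methoxymethoxy)-2-(3-methylbut-2-en-1-yl)benzene | COCOc1cc(F)cc(OCOC)c1CC=C(C)C | intermediate
6 | [6-fluoro-2,4-bis(methoxymethoxy)-3-(3-methylbut-2-en-1-yl)phenyl]lithium | [Li]c1c(F)cc(OCOC)c(CC=C(C)C)c1OCOC | intermediate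
7 | 6-fluoro-2,4-bis(methoxymethoxy)-3-(3-methylbut-2-en-1-yl)benzoic acid | OC(=O)c1c(F)cc(OCOC)c(CC=C(C)C)c1OCOC | intermediate
8 | 4-methoxybenzene-1,3-diol | COc1ccc(O)cc1O | starting material
9 | 1-methoxy-2,4-bis(methoxymethoxy)benzene | COCOc1ccc(OC)c(OCOC)c1 | intermediate
10 | 1-bromo-5-methoxy-2,4-bis(methoxymethoxy)benzene | COCOc1cc(OCOC)c(OC)cc1Br | intermediate
11 | 2-chloro-N-methoxy-N-methylacetamide | CON(C)C(=O)CCl | starting material
12 | [5-methoxy-2,4-bis(methoxymethoxy)phenyl]lithium | [Li]c1cc(OC)c(OCOC)cc1OCOC | intermediate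
13 | 2-chloro-1-[5-methoxy-2,4-bis(methoxymethoxy)phenyl]ethan-1-one | COCOc1cc(OCOC)c(OC)cc1C(=O)CCl | intermediate
14 | (1R)-2-chloro-1-[5-methoxy-2,4-bis(methoxymethoxy)phenyl]ethan-1-ol | COCOc1cc(OCOC)c(OC)cc1[C@@H](O)CCl | intermediate
15 | [6-fluoro-2,4-bis(methoxymethoxy)-3-(3-methylbut-2-en-1-yl)phenyl](1H-imidazol-1-yl)methanone | O=C(c1c(F)cc(OCOC)c(CC=C(C)C)c1OCOC)n1ccnc1 | intermediate
16 | lithium (1S)-2-lithio-1-[5-methoxy-2,4-bis(methoxymethoxy)phenyl]ethan-1-olate | COCOc1cc(OCOC)c(OC)cc1[C@@H](O[Li])C[Li] | intermediate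
17 | lithium (1S)-3-[6-fluoro-2,4-bis(methoxymethoxy)-3-(3-methylbut-2-en-1-yl)phenyl]-1-[5-methoxy-2,4-bis(methoxymethoxy)phenyl]-3-oxopropan-1-olate | COCOc1cc(OCOC)c(OC)cc1[C@@H](O[Li])CC(=O)c1c(F)cc(OCOC)c(CC=C(C)C)c1OCOC | intermediate
18 | (2S)-2-[5-methoxy-2,4-bis(methoxymethoxy)phenyl]-5,7-bis(methoxymethoxy)-6-(3-methylbut-2-en-1-yl)-2,3-dihydro-4H-chromen-4-one | COCOc1cc(OCOC)c(OC)cc1[C@@H]1CC(=O)c2c(O1)cc(OCOC)c(CC=C(C)C)c2OCOC | intermediate
19 | Kushenol V, (2S)-2-(2,4-dihydroxy-5-methoxyphenyl)-5,7-dihydroxy-6-(3-methylbut-2-en-1-yl)-2,3-dihydro-4H-chromen-4-one | COc1cc([C@@H]2CC(=O)c3c(cc(O)c(CC=C(C)C)c3O)O2)c(O)cc1O | target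

**Step count.** Total: 9 steps. Longest linear sequence: 6 steps (steps 4 to 9).

**Steps most likely to fail**

1. Step 8. Several processes could spoil it:
   - a second addition of the alkyllithium to the ketone as it is released;
   - loss of Li2O from 16 to the styrene, or proton transfer from C3' of ring B to the carbanion, before acylation;
   - retro-aldol cleavage of aldolate 17 in competition with ring closure, which would erode the ee at C2 after re-addition;
   - enolisation and opening of ring C in 18.

   The fallback separates the two bond formations and sets out from 7 and 14. Acid 7 is converted (CDI, then MeNHOMe·HCl, CH2Cl2, rt) into the Weinreb amide 6-fluoro-N-methoxy-N-methyl-2,4-bis(methoxymethoxy)-3-(3-methylbut-2-en-1-yl)benzamide F1. Dilithio species 16, made from 14 as above, should add once to F1 at −78 °C because the chelated adduct releases no ketone in the flask. Cold NH4Cl work-up should give the isolable (3S)-1-[6-fluoro-2,4-bis(methoxymethoxy)-3-(3-methylbut-2-en-1-yl)phenyl]-3-hydroxy-3-[5-methoxy-2,4-bis(methoxymethoxy)phenyl]propan-1-one F2, whose ee can be checked. Intramolecular SNAr with Cs2CO3 in DMF at 0 °C then closes ring C and returns to 18.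

2. Step 2. Lithiation could occur at the carbon between F and OMOM instead of between the two OMOM groups, followed by loss of LiF to an aryne. The fallback fixes the position by halogenation and sets out from 1. Iodination (I2, NaHCO3, H2O, 0 °C) should place iodine between the two hydroxyls, as it does for resorcinol, and give 5-fluoro-2-iodobenzene-1,3-diol F3. NaH/MOMCl gives 5-fluoro-2-iodo-1,3-bis(methoxymethoxy)benzene F4. Iodine–lithium exchange (n-BuLi, THF, −78 °C) gives aryllithium 4 independent of C–H acidity, and CuI with 3 returns to 5.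

3. Step 9. Acid could add the 5- or 7-hydroxyl across the prenyl double bond (chroman formation), and could reversibly open ring C at the benzylic C2–O1 bond, which would racemise C2. The fallback avoids protic acid and sets out from 18. TMSOTf and 2,2'-bipyridyl in MeCN at 0 °C should convert the four aryl MOM ethers by silyl transfer into the tetrakis(trimethylsilyl) ether (2S)-2-[5-methoxy-2,4-bis(trimethylsilyloxy)phenyl]-6-(3-methylbut-2-en-1-yl)-5,7-bis(trimethylsilyloxy)-2,3-dihydro-4H-chromen-4-one F5. Water at pH 7 then hydrolyses F5 to 19.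

**Further compounds**
F1 | step 8 | 6-fluoro-N-methoxy-N-methyl-2,4-bis(methoxymethoxy)-3-(3-methylbut-2-en-1-yl)benzamide | CON(C)C(=O)c1c(F)cc(OCOC)c(CC=C(C)C)c1OCOC
F2 | step 8 | (3S)-1-[6-fluoro-2,4-bis(methoxymethoxy)-3-(3-methylbut-2-en-1-yl)phenyl]-3-hydroxy-3-[5-methoxy-2,4-bis(methoxymethoxy)phenyl]propan-1-one | COCOc1cc(OCOC)c(OC)cc1[C@@H](O)CC(=O)c1c(F)cc(OCOC)c(CC=C(C)C)c1OCOC
F3 | step 2 | 5-fluoro-2-iodobenzene-1,3-diol | Oc1cc(F)cc(O)c1I
F4 | step 2 | 5-fluoro-2-iodo-1,3-bis(methoxymethoxy)benzene | COCOc1cc(F)cc(OCOC)c1I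
F5 | step 9 | (2S)-2-[5-methoxy-2,4-bis(trimethylsilyloxy)phenyl]-6-(3-methylbut-2-en-1-yl)-5,7-bis(trimethylsilyloxy)-2,3-dihydro-4H-chromen-4-one | COc1cc([C@@H]2CC(=O)c3c(cc(O[Si](C)(C)C)c(CC=C(C)C)c3O[Si](C)(C)C)O2)c(O[Si](C)(C)C)cc1O[Si](C)(C)C
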